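**Strategy.** The cyclohexane ring (C1, C10–C14; briarane numbering) is read as a [4+2] adduct. C11–C14, carrying both ring oxygens and C20, come from a 1-alkoxy-3-silyloxy diene; C1=C10 comes from an (E)-2-methyl-enal whose geometry gives the trans C2/C9 relationship. One oxazaborolidinium-catalysed Diels–Alder reaction forms C10–C11 and C1–C14 and sets C1, C10 and C14. Because C20 and O14 are trans in the target (an E,Z-diene would be needed), C20 enters as CH2SPh, and C11 and C12 are set afterwards by CBS reduction and hydroxyl-directed hydrogenation. C2 follows by chelation control, the butenolide (C7 from the chiral pool) is attached by Nozaki–Hiyama–Kishi coupling, and ring-closing metathesis closes the ten-membered ring at C5=C6.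

Key step: step 6

Remark on numbering: briarane numbering is used (C1 quaternary carbon with CH3-15, C2 butanoyloxy carbon, C5=C6 ring alkene, C7 lactone CH–O, C8=C17 butenolide alkene, C9 and C14 acetoxy carbons, C10 ring-fusion CH, C11 with CH3-20, C12 hydroxy carbon). β is the face of the cyclohexane ring that carries CH3-15; α is the opposite face.

Abbreviations: PMB = 4-methoxybenzyl, TBS = tert-butyldimethylsilyl, TIPS = triisopropylsilyl, Tf = trifluoromethanesulfonyl.

Assumption: the (R)-configured oxazaborolidinium ion is taken to expose the enal face that leads to the series drawn; if the sense of induction is the opposite, the (S)-catalyst is used.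

**Diene**

Step 1
Reactants: 1 4-(phenylsulfanyl)butan-2-one
Product: 2 3-oxo-5-(phenylsulfanyl)pentanal (hydroxymethylene enol form)
Conditions: LDA (lithium diisopropylamide), THF, −78 °C; HCO2Et, −78 → 0 °C; aq. HCl
Reagents that add atoms: ethyl formate, CCOC=O
Why: Kinetic deprotonation at the methyl group followed by crossed Claisen formylation should give the β-keto aldehyde; the methyl-side enolate cannot expel thiolate.

Step 2
Reactants: 2 3-oxo-5-(phenylsulfanyl)pentanal; 3 (4-methoxyphenyl)methanol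
Product: 4 (E)-1-[(4-methoxybenzyl)oxy]-5-(phenylsulfanyl)pent-1-en-3-one
Conditions: pyridinium 4-toluenesulfonate (cat.), benzene, reflux, Dean–Stark
Reagents that add atoms: none
Why: Acid-catalysed condensation of the alcohol at the formyl carbon (vinylogous ester formation) should give the conjugated (E)-enol ether as the thermodynamic product.

Step 3
Reactants: 4 (E)-1-[(4-methoxybenzyl)oxy]-5-(phenylsulfanyl)pent-1-en-3-one
Product: 5 (1E,3Z)-1-[(4-methoxybenzyl)oxy]-3-(tert-butyldimethylsilyloxy)-5-(phenylsulfanyl)penta-1,3-diene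
Conditions: TBSOTf, Et3N, Et2O, 0 °C
Reagents that add atoms: tert-butyldimethylsilyl trifluoromethanesulfonate, CC(C)(C)[Si](C)(C)OS(=O)(=O)C(F)(F)F
Why: Soft enolization and O-silylation of the vinylogous ester should give the Danishefsky-type diene with the (Z)-silyl enol ether, which places CH2SPh in the outside position.

**Dienophile**

Step 4
Reactants: 6 3-methylbut-2-en-1-ol
Product: 7 1-methoxy-4-{[(3-methylbut-2-en-1-yl)oxy]methyl}benzene
Conditions: NaH, PMBCl, Bu4NI (cat.), THF, 0 °C → rt
Reagents that add atoms: 4-methoxybenzyl chloride, COc1ccc(CCl)cc1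
Why: Williamson etherification of the primary allylic alkoxide.

Step 5
Reactants: 7 1-methoxy-4-{[(3-methylbut-2-en-1-yl)oxy]methyl}benzene
Product: 9 (E)-4-[(4-methoxybenzyl)oxy]-2-methylbut-2-enal, via (E)-allylic alcohol 8 (not isolated)
Conditions: SeO2 (cat.), tBuOOH, CH2Cl2, rt; then MnO2, CH2Cl2, rt
Reagents that add atoms: tert-butyl hydroperoxide, CC(C)(C)OO
Why: SeO2-catalysed allylic oxidation (ene reaction, then [2,3]-shift) attacks the (E)-methyl group of the trisubstituted alkene, and MnO2 should oxidize the allylic alcohol to the (E)-enal.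

**Key step and core**

Step 6
Reactants: 5 diene; 9 (E)-enal
Product: 10 Diels–Alder adduct (C1 β-CH3/α-CHO, C10 β-CH2OPMB, C11 α-CH2SPh, C12 OTBS enol ether, C14 α-OPMB)
Conditions: (R)-1-(2-methylphenyl)-3,3-diphenyltetrahydro-1H,3H-pyrrolo[1,2-c][1,3,2]oxazaborole (20 mol %) activated with HN(SO2CF3)2 (20 mol %), CH2Cl2, −78 → −40 °C
Reagents that add atoms: none
Why: The oxazaborolidinium ion binds the formyl oxygen of the s-trans enal and lowers its LUMO, and the diene adds in a concerted, asynchronous [4+2] cycloaddition in which its nucleophilic C11 terminus bonds to the β-carbon C10 and its oxygenated C14 terminus to the α-carbon C1; the closest known reaction type is the oxazaborolidinium-catalysed enantioselective Diels–Alder reaction of 2-substituted enals with 1-alkoxy-3-silyloxy dienes. The cyclohexene ring C1–C14–C13–C12–C11–C10 closes in one suprafacial–suprafacial event that forms both C–C bonds. The (E)-geometry of the enal is transferred stereospecifically into the trans relationship of CHO (C2) and CH2OPMB (C9) at C1/C10; the endo orientation of the boron-bound formyl group places the outside OPMB at C14 (and the outside CH2SPh at C11) cis to CHO; the catalyst shields one enal face and fixes the absolute configuration. The step needs C=C rather than C=O addition, the correct regiochemistry, and endo and facial selectivity: the α-methyl group and the catalyst complex favour carbocyclic addition, the 1,3-dioxygenation of the diene dictates the regiochemistry, and the catalyst secures endo and facial control. The configuration formed at C11 is not needed, because C11 becomes sp2 in step 9 and is reset in step 11.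

Step 7
Reactants: 10 Diels–Alder adduct; 11 2-(2-bromoethyl)-2-methyl-1,3-dioxolane
Product: 14 C2 butanoate carrying the 2-(2-methyl-1,3-dioxolan-2-yl)ethyl chain, via Grignard reagent 12 (not isolated), via bromomagnesium alkoxide 13 (not isolated)
Conditions: 11, Mg, THF, rt; 10, MgBr2·OEt2, CH2Cl2, −78 °C; then (PrCO)2O, DMAP, −78 → 0 °C
Reagents that add atoms: butanoic anhydride, CCCC(=O)OC(=O)CCC
Why: Chelation-controlled Grignard addition (Cram chelate): magnesium bridges the formyl oxygen and the α-oriented C14 OPMB oxygen, the nucleophile attacks from the side of the C1 methyl group rather than from ring carbon C10, which sets C2, and the alkoxide is acylated in the same flask.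

Step 8
Reactants: 14 C2 butanoate silyl enol ether
Product: 15 C12 ketone
Conditions: HF·pyridine, pyridine, THF, 0 °C
Reagents that add atoms: none
Why: Fluoride cleavage of the silyl enol ether with protonation at C13 should release the ketone without touching the PMB ethers, the ketal or the ester.

Step 9
Reactants: 15 C12 ketone
Product: 17 C11 exo-methylene ketone, via sulfoxide 16 (not isolated)
Conditions: mCPBA (1.05 equiv), CH2Cl2, −78 °C; then toluene, CaCO3, 80 °C
Reagents that add atoms: none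
Why: Sulfide oxidation and thermal sulfoxide syn-elimination through the only β-hydrogen (the acidic C11–H) should give the C11=C20 enone regiospecifically, under neutral conditions that leave the β-OPMB group at C14 in place.

Step 10
Reactants: 17 C11 exo-methylene ketone
Product: 18 12α-allylic alcohol
Conditions: (S)-1-methyl-3,3-diphenyltetrahydro-1H,3H-pyrrolo[1,2-c][1,3,2]oxazaborole (0.3 equiv), catecholborane, toluene, −78 °C
Reagents that add atoms: none
Why: Corey–Bakshi–Shibata reduction; reagent-controlled 1,2-reduction with the alkene-bearing C11 as the large group should give the 12α-alcohol, cis to the C14 oxygen.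

Step 11
Reactants: 18 12α-allylic alcohol
Product: 19 11β-methyl 12α-alcohol
Conditions: [Ir(cod)(PCy3)(py)]PF6 (5 mol %), H2 (1 atm), CH2Cl2, 0 °C → rt
Reagents that add atoms: none
Why: Hydroxyl-directed hydrogenation (Crabtree catalyst): iridium bound to the 12α-hydroxyl delivers H2 to the α face of C11=C20, so that H11 is α and CH3-20 β; no other alkene is present at this stage.

Step 12
Reactants: 19 11β-methyl 12α-alcohol
Product: 20 12-OTIPS ether
Conditions: TIPSOTf, 2,6-lutidine, CH2Cl2, 0 °C → rt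
Reagents that add atoms: triisopropylsilyl trifluoromethanesulfonate, CC(C)[Si](OS(=O)(=O)C(F)(F)F)(C(C)C)C(C)C
Why: Silylation of the secondary alcohol with the reactive silyl triflate; TIPS survives the later acid and oxidation steps.

Step 13
Reactants: 20 12-OTIPS ether
Product: 21 C5 methyl ketone
Conditions: 1 M HCl, THF, rt
Reagents that add atoms: water, O
Why: Acid hydrolysis of the dioxolane; PMB ethers, the TIPS ether and the butanoate should be stable to dilute acid.

Step 14
Reactants: 21 C5 methyl ketone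
Product: 22 isopropenyl compound
Conditions: Ph3PCH3Br, KOtBu, THF, 0 °C → rt
Reagents that add atoms: methyltriphenylphosphonium bromide, C[P+](c1ccccc1)(c1ccccc1)c1ccccc1.[Br-]
Why: Wittig methylenation; the methyl ketone reacts far faster than the hindered butanoate.

Step 15
Reactants: 22 isopropenyl compound
Product: 23 9,14-diol (primary C9 alcohol, secondary C14 alcohol)
Conditions: DDQ (2.5 equiv), CH2Cl2/pH 7 buffer, 0 °C → rt
Reagents that add atoms: none
Why: Oxidative cleavage of both PMB ethers by hydride abstraction at the electron-rich benzylic positions; the silyl ether, ester and alkene are not affected.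

Step 16
Reactants: 23 9,14-diol
Product: 24 C9 aldehyde
Conditions: TEMPO (10 mol %), PhI(OAc)2, CH2Cl2, rt
Reagents that add atoms: none
Why: Oxoammonium oxidation is selective for the primary alcohol over the hindered neopentyl C14 alcohol; the trans relationship of O14 and C9 prevents lactol formation.

**Butenolide fragment**

Step 17
Reactants: 25 (S)-3-hydroxyoxolan-2-one
Product: 27 methyl (S)-2-hydroxy-4-(phenylselanyl)butanoate, via sodium carboxylate 26 (not isolated)
Conditions: PhSeSePh, NaBH4, EtOH; then 25, DMF, 110 °C; then MeI, rt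
Reagents that add atoms: diphenyl diselenide, c1ccc([Se][Se]c2ccccc2)cc1; iodomethane, CI
Why: SN2 opening of the lactone at the O-alkyl carbon by the soft selenolate, then O-methylation of the carboxylate; the stereocenter is not involved.

Step 18
Reactants: 27 methyl (S)-2-hydroxy-4-(phenylselanyl)butanoate
Product: 28 methyl (S)-4-(phenylselanyl)-2-(propanoyloxy)butanoate
Conditions: EtCOCl, pyridine, DMAP (cat.), CH2Cl2, 0 °C
Reagents that add atoms: propanoyl chloride, CCC(Cl)=O
Why: Acylation of the secondary alcohol.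

Step 19
Reactants: 28 methyl (S)-4-(phenylselanyl)-2-(propanoyloxy)butanoate
Product: 29 (S)-4-hydroxy-3-methyl-5-[2-(phenylselanyl)ethyl]furan-2(5H)-one
Conditions: LiN(SiMe3)2 (2.2 equiv), THF, −78 → 0 °C; then 1 M HCl
Reagents that add atoms: none
Why: Dieckmann (Lacey) cyclization of the propanoate enolate onto the methyl ester gives the tetronic acid; with an alkyl (not vinyl) substituent the C7 hydrogen should be retained.

Step 20
Reactants: 29 tetronic acid
Product: 30 (S)-4-methyl-5-oxo-2-[2-(phenylselanyl)ethyl]-2,5-dihydrofuran-3-yl trifluoromethanesulfonate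
Conditions: Tf2O, iPr2NEt, CH2Cl2, −78 °C
Reagents that add atoms: trifluoromethanesulfonic anhydride, O=S(=O)(OS(=O)(=O)C(F)(F)F)C(F)(F)F
Why: O-sulfonylation of the acidic enol gives the enol triflate needed for coupling.

Step 21
Reactants: 30 selenide triflate
Product: 32 (S)-4-methyl-5-oxo-2-vinyl-2,5-dihydrofuran-3-yl trifluoromethanesulfonate, via selenoxide 31 (not isolated)
Conditions: mCPBA (1.0 equiv), CH2Cl2, −78 °C; then pyridine, → rt
Reagents that add atoms: none
Why: Selenoxide syn-elimination at room temperature unmasks the vinyl group only after all strongly basic steps, so that C7 is not racemized.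

**Union and endgame**

Step 22
Reactants: 24 C9 aldehyde; 32 vinyl butenolide triflate
Product: 33 C9 carbinol (mixture of C9 epimers)
Conditions: CrCl2 (6 equiv), NiCl2 (2 mol %), DMF, rt
Reagents that add atoms: none
Why: Nozaki–Hiyama–Kishi coupling: nickel-catalysed formation of the alkenylchromium species from the enol triflate and its chemoselective addition to the aldehyde in the presence of ester, lactone and free hydroxyl; the C9 configuration is corrected in steps 23 and 24.

Step 23
Reactants: 33 C9 carbinol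
Product: 34 C9 ketone
Conditions: MnO2 (excess), CH2Cl2, rt
Reagents that add atoms: none
Why: MnO2 oxidizes only the allylic C9 alcohol (allylic to the butenolide alkene) and leaves the saturated C14 alcohol.

Step 24
Reactants: 34 C9 ketone
Product: 35 (9S)-alcohol
Conditions: NaBH4, CeCl3·7H2O, MeOH, −78 °C
Reagents that add atoms: none
Why: Luche 1,2-reduction under Felkin–Anh control by C10 (hydride anti to the quaternary C1) should give the (9S)-alcohol, the epimer that direct Felkin addition of the alkenyl group to the aldehyde does not favour.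

Step 25
Reactants: 35 (9S)-alcohol
Product: 36 9,14-diacetate
Conditions: Ac2O, pyridine, DMAP (cat.), CH2Cl2, 0 °C → rt
Reagents that add atoms: acetic anhydride, CC(=O)OC(C)=O
Why: Nucleophile-catalysed acetylation of both free secondary alcohols; 12-OH is masked as the TIPS ether.

Step 26
Reactants: 36 9,14-diacetate
Product: 37 macrocycle 12-OTIPS ether
Conditions: second-generation Grubbs catalyst RuCl2(=CHPh)(H2IMes)(PCy3) (15 mol %), 1,4-benzoquinone, toluene (1 mM), 80 °C
Reagents that add atoms: none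
Why: Ring-closing metathesis between the C6 vinyl group and the 1,1-disubstituted C5 alkene; the ten-membered ring strongly favours the trisubstituted alkene with C4 and C7 cis, the (Z)-geometry of the target.

Step 27
Reactants: 37 macrocycle 12-OTIPS ether
Product: 38 CNP0281577.2
Conditions: HF·pyridine, THF, rt
Reagents that add atoms: none
Why: Fluoride cleavage of the silyl ether under conditions that leave the acetates, the butanoate and the butenolide intact.

**Compound list**

1 | 4-(phenylsulfanyl)butan-2-one | CC(=O)CCSc1ccccc1 | starting material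
2 | 3-oxo-5-(phenylsulfanyl)pentanal (enol form in solution) | O=CCC(=O)CCSc1ccccc1 | intermediate
3 | (4-methoxyphenyl)methanol | COc1ccc(CO)cc1 | starting material
4 | (E)-1-[(4-methoxybenzyl)oxy]-5-(phenylsulfanyl)pent-1-en-3-one | COc1ccc(CO/C=C/C(=O)CCSc2ccccc2)cc1 | intermediate
5 | (1E,3Z)-1-[(4-methoxybenzyl)oxy]-3-(tert-butyldimethylsilyloxy)-5-(phenylsulfanyl)penta-1,3-diene | COc1ccc(CO/C=C/C(O[Si](C)(C)C(C)(C)C)=C/CSc2ccccc2)cc1 | intermediate
6 | 3-methylbut-2-en-1-ol | CC(C)=CCO | starting material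
7 | 1-methoxy-4-{[(3-methylbut-2-en-1-yl)oxy]methyl}benzene | CC(C)=CCOCc1ccc(OC)cc1 | intermediate
8 | (E)-4-[(4-methoxybenzyl)oxy]-2-methylbut-2-en-1-ol | OC/C(C)=C/COCc1ccc(OC)cc1 | intermediate
9 | (E)-4-[(4-methoxybenzyl)oxy]-2-methylbut-2-enal | O=C/C(C)=C/COCc1ccc(OC)cc1 | intermediate
10 | Diels–Alder adduct: cyclohexene with C1 β-CH3 and α-CHO, C10 β-CH2OPMB, C11 α-CH2SPh, C12 OTBS (C12=C13), C14 α-OPMB | O=C[C@@]1(C)[C@@H](OCc2ccc(OC)cc2)C=C(O[Si](C)(C)C(C)(C)C)[C@@H](CSc2ccccc2)[C@@H]1COCc3ccc(OC)cc3 | intermediate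
11 | 2-(2-bromoethyl)-2-methyl-1,3-dioxolane | CC1(CCBr)OCCO1 | starting material
12 | [2-(2-methyl-1,3-dioxolan-2-yl)ethyl]magnesium bromide | CC1(CC[Mg]Br)OCCO1 | intermediate
13 | bromomagnesium alkoxide of the C2 carbinol from 10 and 12 | Br[Mg]O[C@@H](CCC1(C)OCCO1)[C@@]2(C)[C@@H](OCc3ccc(OC)cc3)C=C(O[Si](C)(C)C(C)(C)C)[C@@H](CSc3ccccc3)[C@@H]2COCc4ccc(OC)cc4 | intermediate
14 | C2 butanoate of that carbinol (C2 configured as in the target; ketal side chain; rest as 10) | CCCC(=O)O[C@@H](CCC1(C)OCCO1)[C@@]2(C)[C@@H](OCc3ccc(OC)cc3)C=C(O[Si](C)(C)C(C)(C)C)[C@@H](CSc3ccccc3)[C@@H]2COCc4ccc(OC)cc4 | intermediate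
15 | C12 ketone (C11 α-CH2SPh, C14 α-OPMB) | CCCC(=O)O[C@@H](CCC1(C)OCCO1)[C@@]2(C)[C@@H](OCc3ccc(OC)cc3)CC(=O)[C@@H](CSc3ccccc3)[C@@H]2COCc4ccc(OC)cc4 | intermediate
16 | sulfoxide of 15 (mixture at sulfur) | CCCC(=O)O[C@@H](CCC1(C)OCCO1)[C@@]2(C)[C@@H](OCc3ccc(OC)cc3)CC(=O)[C@@H](CS(=O)c3ccccc3)[C@@H]2COCc4ccc(OC)cc4 | intermediate
17 | C11 exo-methylene C12 ketone | CCCC(=O)O[C@@H](CCC1(C)OCCO1)[C@@]2(C)[C@@H](OCc3ccc(OC)cc3)CC(=O)C(=C)[C@@H]2COCc4ccc(OC)cc4 | intermediate
18 | 12α-allylic alcohol (C11=C20) | CCCC(=O)O[C@@H](CCC1(C)OCCO1)[C@@]2(C)[C@@H](OCc3ccc(OC)cc3)C[C@@H](O)C(=C)[C@@H]2COCc4ccc(OC)cc4 | intermediate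
19 | 11β-methyl 12α-alcohol | CCCC(=O)O[C@@H](CCC1(C)OCCO1)[C@@]2(C)[C@@H](OCc3ccc(OC)cc3)C[C@@H](O)[C@H](C)[C@@H]2COCc4ccc(OC)cc4 | intermediate
20 | 12α-OTIPS ether of 19 | CCCC(=O)O[C@@H](CCC1(C)OCCO1)[C@@]2(C)[C@@H](OCc3ccc(OC)cc3)C[C@@H](O[Si](C(C)C)(C(C)C)C(C)C)[C@H](C)[C@@H]2COCc4ccc(OC)cc4 | intermediate
21 | C5 methyl ketone (3-oxobutyl chain at C2) | CCCC(=O)O[C@@H](CCC(C)=O)[C@@]1(C)[C@@H](OCc2ccc(OC)cc2)C[C@@H](O[Si](C(C)C)(C(C)C)C(C)C)[C@H](C)[C@@H]1COCc3ccc(OC)cc3 | intermediate
22 | isopropenyl compound (3-methylbut-3-enyl chain at C2) | CCCC(=O)O[C@@H](CCC(C)=C)[C@@]1(C)[C@@H](OCc2ccc(OC)cc2)C[C@@H](O[Si](C(C)C)(C(C)C)C(C)C)[C@H](C)[C@@H]1COCc3ccc(OC)cc3 | intermediate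
23 | 9,14-diol (C10 β-CH2OH, C14 α-OH) | CCCC(=O)O[C@@H](CCC(C)=C)[C@@]1(C)[C@@H](O)C[C@@H](O[Si](C(C)C)(C(C)C)C(C)C)[C@H](C)[C@@H]1CO | intermediate
24 | C9 aldehyde (C10 β-CHO, C14 α-OH) | CCCC(=O)O[C@@H](CCC(C)=C)[C@@]1(C)[C@@H](O)C[C@@H](O[Si](C(C)C)(C(C)C)C(C)C)[C@H](C)[C@@H]1C=O | intermediate
25 | (S)-3-hydroxyoxolan-2-one | O[C@H]1CCOC1=O | starting material
26 | sodium (S)-2-hydroxy-4-(phenylselanyl)butanoate | [Na+].[O-]C(=O)[C@@H](O)CC[Se]c1ccccc1 | intermediate
27 | methyl (S)-2-hydroxy-4-(phenylselanyl)butanoate | COC(=O)[C@@H](O)CC[Se]c1ccccc1 | intermediate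
28 | methyl (S)-4-(phenylselanyl)-2-(propanoyloxy)butanoate | COC(=O)[C@@H](OC(=O)CC)CC[Se]c1ccccc1 | intermediate
29 | (S)-4-hydroxy-3-methyl-5-[2-(phenylselanyl)ethyl]furan-2(5H)-one | O=C1O[C@@H](CC[Se]c2ccccc2)C(O)=C1C | intermediate
30 | (S)-4-methyl-5-oxo-2-[2-(phenylselanyl)ethyl]-2,5-dihydrofuran-3-yl trifluoromethanesulfonate | O=C1O[C@@H](CC[Se]c2ccccc2)C(OS(=O)(=O)C(F)(F)F)=C1C | intermediate
31 | selenoxide of 30 | O=C1O[C@@H](CC[Se](=O)c2ccccc2)C(OS(=O)(=O)C(F)(F)F)=C1C | intermediate
32 | (S)-4-methyl-5-oxo-2-vinyl-2,5-dihydrofuran-3-yl trifluoromethanesulfonate | O=C1O[C@@H](C=C)C(OS(=O)(=O)C(F)(F)F)=C1C | intermediate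
33 | C9 carbinol, C9 epimer mixture (butenolide attached at C8) | CCCC(=O)O[C@@H](CCC(C)=C)[C@@]1(C)[C@@H](O)C[C@@H](O[Si](C(C)C)(C(C)C)C(C)C)[C@H](C)[C@@H]1C(O)C2=C(C)C(=O)O[C@H]2C=C | intermediate
34 | C9 ketone | CCCC(=O)O[C@@H](CCC(C)=C)[C@@]1(C)[C@@H](O)C[C@@H](O[Si](C(C)C)(C(C)C)C(C)C)[C@H](C)[C@@H]1C(=O)C2=C(C)C(=O)O[C@H]2C=C | intermediate
35 | (9S)-alcohol (9,14-diol) | CCCC(=O)O[C@@H](CCC(C)=C)[C@@]1(C)[C@@H](O)C[C@@H](O[Si](C(C)C)(C(C)C)C(C)C)[C@H](C)[C@@H]1[C@H](O)C2=C(C)C(=O)O[C@H]2C=C | intermediate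
36 | 9,14-diacetate (metathesis precursor) | CCCC(=O)O[C@@H](CCC(C)=C)[C@@]1(C)[C@@H](OC(C)=O)C[C@@H](O[Si](C(C)C)(C(C)C)C(C)C)[C@H](C)[C@@H]1[C@H](OC(C)=O)C2=C(C)C(=O)O[C@H]2C=C | intermediate
37 | macrocycle, 12-OTIPS ether of the target | CCCC(=O)O[C@H]1CC/C(C)=C\[C@@H]2OC(=O)C(C)=C2[C@@H](OC(C)=O)[C@H]2[C@@H](C)[C@H](O[Si](C(C)C)(C(C)C)C(C)C)C[C@H](OC(C)=O)[C@@]21C | intermediate
38 | CNP0281577.2 | CCCC(=O)O[C@H]1CC/C(C)=C\[C@@H]2OC(=O)C(C)=C2[C@@H](OC(C)=O)[C@H]2[C@@H](C)[C@H](O)C[C@H](OC(C)=O)[C@@]21C | target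

**Totals.** Total step count: 27. Longest linear sequence: 20 steps (steps 1–3, 6–16 and 22–27).

**Steps most likely to fail**

1. Step 6. The α,β-disubstituted enal may react too slowly with the 4-substituted diene, the diene may add to the formyl C=O instead, or endo and facial selectivity may erode. Fallback (sets out from 3 and 9, returns at 17): commercial (E)-4-methoxybut-3-en-2-one is transetherified with 3 (pyridinium 4-toluenesulfonate, toluene) to (E)-4-[(4-methoxybenzyl)oxy]but-3-en-2-one F1 and silylated (TBSOTf, Et3N) to the unsubstituted, more reactive diene F2. F2 undergoes the same catalysed cycloaddition with 9 to give the adduct without C20 F3. F3 is carried through the conditions of steps 7 and 8 to the butanoate F4 and the ketone F5. Kinetic deprotonation at C11 (LDA, −78 °C; the C13 methylene is shielded by the alkoxylated, neopentyl C14) and trapping with dimethylmethylideneammonium iodide gives the Mannich base F6; quaternization and elimination (MeI; NaHCO3) give 17.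

2. Step 26. Oligomerization or non-productive metathesis may win over closure of the strained ten-membered ring with a trisubstituted alkene. Fallback (sets out from 35, returns at 37): the order of events is changed and the ring is closed before acylation, on diol 35, where the C9/C14 region is less crowded (second-generation Hoveyda–Grubbs catalyst RuCl2(=CH-2-iPrOC6H4)(H2IMes), toluene, high dilution), to give the macrocyclic 9,14-diol F10; acetylation under the conditions of step 25 gives 37.

3. Step 7. Facial selectivity at the formyl group may be poor if chelation is incomplete, and in situ acylation of the hindered alkoxide may be incomplete. Fallback (sets out from 10, returns at 14): the Grignard addition is run without anhydride to give the C2 alcohol as an epimer mixture F7; Parikh–Doering oxidation (SO3·pyridine, DMSO, iPr2NEt) gives the C2 ketone F8; reagent-controlled reduction with the (R)-configured CBS oxazaborolidine and catecholborane (quaternary C1 as the large group) gives the single C2 alcohol F9; butanoic anhydride and DMAP give 14.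

**Further compounds**

F1 | step 6 | (E)-4-[(4-methoxybenzyl)oxy]but-3-en-2-one | COc1ccc(CO/C=C/C(C)=O)cc1
F2 | step 6 | (E)-1-[(4-methoxybenzyl)oxy]-3-(tert-butyldimethylsilyloxy)buta-1,3-diene | COc1ccc(CO/C=C/C(=C)O[Si](C)(C)C(C)(C)C)cc1
F3 | step 6 | Diels–Alder adduct without C20 (C11 = CH2) | O=C[C@@]1(C)[C@@H](OCc2ccc(OC)cc2)C=C(O[Si](C)(C)C(C)(C)C)C[C@@H]1COCc3ccc(OC)cc3
F4 | step 6 | C2 butanoate of the adduct without C20 | CCCC(=O)O[C@@H](CCC1(C)OCCO1)[C@@]2(C)[C@@H](OCc3ccc(OC)cc3)C=C(O[Si](C)(C)C(C)(C)C)C[C@@H]2COCc4ccc(OC)cc4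
F5 | step 6 | C12 ketone without C20 | CCCC(=O)O[C@@H](CCC1(C)OCCO1)[C@@]2(C)[C@@H](OCc3ccc(OC)cc3)CC(=O)C[C@@H]2COCc4ccc(OC)cc4
F6 | step 6 | C11 (dimethylamino)methyl ketone (Mannich base) | CCCC(=O)O[C@@H](CCC1(C)OCCO1)[C@@]2(C)[C@@H](OCc3ccc(OC)cc3)CC(=O)C(CN(C)C)[C@@H]2COCc4ccc(OC)cc4
F7 | step 7 | C2 alcohol, epimer mixture | OC(CCC1(C)OCCO1)[C@@]2(C)[C@@H](OCc3ccc(OC)cc3)C=C(O[Si](C)(C)C(C)(C)C)[C@@H](CSc3ccccc3)[C@@H]2COCc4ccc(OC)cc4
F8 | step 7 | C2 ketone | O=C(CCC1(C)OCCO1)[C@@]2(C)[C@@H](OCc3ccc(OC)cc3)C=C(O[Si](C)(C)C(C)(C)C)[C@@H](CSc3ccccc3)[C@@H]2COCc4ccc(OC)cc4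
F9 | step 7 | C2 alcohol, single epimer (free alcohol of 13) | O[C@@H](CCC1(C)OCCO1)[C@@]2(C)[C@@H](OCc3ccc(OC)cc3)C=C(O[Si](C)(C)C(C)(C)C)[C@@H](CSc3ccccc3)[C@@H]2COCc4ccc(OC)cc4
F10 | step 26 | macrocyclic 9,14-diol 12-OTIPS ether | CCCC(=O)O[C@H]1CC/C(C)=C\[C@@H]2OC(=O)C(C)=C2[C@@H](O)[C@H]2[C@@H](C)[C@H](O[Si](C(C)C)(C(C)C)C(C)C)C[C@H](O)[C@@]21C
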